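## The problem

3,5,4'-Trihydroxy-6,7,8-trimethoxyflavone 20 is a flat, achiral flavonol, and its difficulty sits almost entirely in ring A. C5, C6, C7 and C8 each carry oxygen, C8a carries the ring oxygen O1 and C4a the C4 carbonyl, so ring A has no C–H left and cannot be finished by electrophilic substitution or directed metalation. The oxygens must also be told apart: the hydroxyls at C3, C5 and C4' end free while the methoxyls at C6, C7 and C8 stay, which rules out any global demethylation and makes the 5-OH/8-OMe pair (a hydroquinone monoether) the point where differentiation is hardest. The ring system is otherwise simple (ring B hangs on C2 by one C–C bond, ring C is fused to ring A at C4a–C8a), and since the target has no stereocentre, C2 and C4 of any flavan intermediate are transient; C2 is set without control and then directs C4, so single diastereomers can be carried. Rough treatment is not tolerated by the pentaoxygenated ring A (oxidised to a quinone once the 5-phenol is free), by the benzylic C4–O bond of flavan-4-ol intermediates (ionised easily, with oxygen at both ortho positions and the para position), or by the acid-labile protecting groups used here. The enabling feature is that C5–C6–C7–C8, one oxygen on each carbon, is a contiguous four-carbon unit that maps atom for atom onto dimethyl squarate, while C4a and C8a–O1 correspond to the enol-ether double bond of a 2-aryl-3,4-dihydro-2H-pyran. Ring A can therefore be built around its oxygens by a cyclobutenone ring expansion.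

## Retrosynthesis

**20 from 19.** The last operation should only unmask. Cutting the O–CH2OCH3 bond at C5 and the O–C(CH3)3 bond at C4' leads to flavonol 19. Both ethers fall to mild acid that leaves aryl methyl ethers alone, so no selective demethylation is needed. A benzyl ether at C4' was set aside because it would meet tert-butyllithium earlier in the route (benzylic lithiation); the tert-butyl ether is inert there and its aldehyde 1 is a catalogue compound.

**19 from 17.** The C3–O bond is cut next, leading to flavone 17. Carrying the C3 oxygen from the start would need an oxygenated diene and would complicate the metalation; nitrosation of a flavanone needs hot mineral acid; alkaline peroxide on a 6'-substituted chalcone tends to give aurones. Epoxidation of the C2=C3 bond and acid isomerisation of the epoxide is neutral-to-mild and has been run on polymethoxyflavones. The forward reaction must oxidise the push–pull alkene without touching ring A.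

**17 from 13 through 15 and 14.** No skeletal bond is cut here; only the oxidation level of ring C changes. Flavone 17 comes from flavan-4-ol 15 by oxidation of C4 and dehydrogenation across C2–C3. Alcohol 15 comes from silyl ether 14, and 14 from phenol 13 by capping the 5-hydroxyl. The cap goes on before the silyl group comes off because a free 5-phenol para to the 8-methoxyl would not survive the oxidant, and a free ortho-hydroxybenzylic alcohol invites quinone methide formation.

**13 from 10 (key disconnection).** Ring A is opened at C4a–C5 and traced to the four-membered ring of cyclobutenone 10. Against cuts that start from a pentaoxygenated benzene, this one never has to oxygenate or deoxygenate an arene: the ketene oxygen becomes the free 5-OH and the three methoxyls are already in place. The precursor is much simpler, a squarate adduct of a dihydropyran with two spectator stereocentres. The forward reaction must open the cyclobutenone with the alkenyl group turned inward and close onto the enol-ether carbon.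

**10 from 6 and 7.** The bond between the pyran C6 and the cyclobutenone sp3 carbon (the future C8–C8a bond) is cut, together with the O–CH3 bond of the future 8-methoxyl. This gives dihydropyran 6 as its C6 anion and dimethyl squarate 7. Metalation of a cyclic enol ether alpha to oxygen and 1,2-addition to a squarate ester are both standard. The C4 oxygen is carried as a triisopropylsilyl ether because smaller silyl groups can be deprotonated at their Si–CH3 groups by tert-butyllithium.

**6 from 1 and 2 through 5 and 4.** Silyl ether 6 comes from allylic alcohol 5, and 5 from dihydropyranone 4 by 1,2-reduction. In 4 the C2–C3 and O1–C6 bonds (pyran numbering) are cut in a hetero-Diels–Alder sense, giving 4-tert-butoxybenzaldehyde 1 and diene 2. This sets the whole C2-aryl pyran in one step from purchased materials, where an aldol and cyclisation sequence would need several steps. The forward sequence must give the cis alcohol and keep the acid-labile aryl ether intact.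

## Roads not taken

**Alternative 1:** The cut removes all of ring C from a benzene ring: O1–C8a, C4–C4a and O1–C2. In the forward step CsF would convert 3,4,5,6-tetramethoxy-2-(trimethylsilyl)phenyl trifluoromethanesulfonate A1 into 3,4,5,6-tetramethoxybenzyne A2. The carboxylate of 3-(4-benzyloxyphenyl)propiolic acid A3 would add through oxygen to A2, the aryl anion would take over the acyl group, and the phenoxide so formed would close 6-endo onto the ynone to give 2-(4-benzyloxyphenyl)-5,6,7,8-tetramethoxychromen-4-one A4.
- Merits: ring C forms in one flask from two pieces, A2 is symmetric so there is no regiochemical question, A3 is a simple arylpropiolic acid, and the conditions are mild. It is more convergent than the chosen plan.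
- Weak points: A1 is a hexasubstituted benzene that must itself be made in several steps from a pentasubstituted phenol, so the ring A problem is moved, not solved. A4 has a 5-methyl ether that must be cleaved selectively and no C3 oxygen. The aryl anion sits beside a methoxyl and may be protonated before acyl transfer, and 5-exo closure to an aurone competes.
- Comparison: after its key step this road needs about as many steps from A4 as the chosen endgame, and chelation-directed 5-demethylation is reliable. The chosen plan sets against it that all three building blocks are purchased and that the 5-hydroxyl is born free and differentiated.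

**Alternative 2:** The cut is O1–C8a alone. In the forward step (NH4)2Ce(NO3)6 in aqueous acetonitrile would oxidise 2-(benzyloxy)-1-(4-benzyloxyphenyl)-3-(2,3,4,5-tetramethoxyphenyl)propane-1,3-dione A5 at its para-dimethoxy pair to the acylquinone 2-(benzyloxy)-1-(4-benzyloxyphenyl)-3-(4,5-dimethoxy-3,6-dioxocyclohexa-1,4-dien-1-yl)propane-1,3-dione A6. The enol oxygen of A6 then adds to the quinone CH carbon to give 3-(benzyloxy)-2-(4-benzyloxyphenyl)-5,8-dihydroxy-6,7-dimethoxychromen-4-one A7.
- Merits: the C3 oxygen is present in A5 from the start, which is a real advantage over the chosen plan, where C3 is oxidised late. The arene is cheap, and the 8-hydroxyl of A7 can be methylated selectively because the 5-hydroxyl is hydrogen-bonded to the carbonyl.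
- Weak points: in A5 a strong one-electron oxidant meets an enolisable alpha-alkoxy diketone and two benzyl ethers. A6 is a highly reactive electrophile, and hydroquinone A7 can be re-oxidised in the same flask. The sequence is oxidise, reduce, methylate, hydrogenolyse.
- Comparison: the length is comparable and possibly shorter. The chosen plan sets against it that no oxidant touches ring A and that the 5-OH/8-OMe pattern is fixed by connectivity, not by a selective methylation of an air-sensitive hydroquinone such as A7.

**Alternative 3:** The cut is C4–C4a and O1–C2. In the forward step 2,3,4,5-tetramethoxyphenol A8 and ethyl 2-(benzyloxy)-3-(4-benzyloxyphenyl)-3-oxopropanoate A9 would be heated together without solvent at about 240 °C. Acylketene C-acylation at the one free CH of A8 and cyclodehydration would give 3-(benzyloxy)-2-(4-benzyloxyphenyl)-5,6,7,8-tetramethoxychromen-4-one A10.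
- Merits: this is the shortest road on paper. A8 has a single CH, A9 brings the C3 oxygen, and from A10 only selective 5-demethylation and hydrogenolysis remain.
- Weak points: the temperature is harsh for the benzyl ethers of A9 and for an electron-rich phenol. The only reacting carbon of A8 is flanked by a hydroxyl and a methoxyl. O-acylation and closure in the coumarin sense compete with formation of A10. A8 is not a catalogue compound and needs its own synthesis.
- Comparison: in step count this road beats the chosen plan if the condensation of A8 with A9 behaves. The chosen plan sets against it a pericyclic step near 110 °C whose outcome is fixed by connectivity, and a product whose 5-hydroxyl is already free.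

Key step: step 5

Remark on the chemistry: all chiral intermediates are racemic (the target has no stereocentre); SMILES show the (2S,4S) enantiomer of the cis series. Compounds 1, 2 and 7 are taken as purchased.

## Route

Step 1
Reactants: 1 4-tert-butoxybenzaldehyde; 2 (E)-1-methoxy-3-(trimethylsilyloxy)buta-1,3-diene
Product: 4 2-(4-tert-butoxyphenyl)-2,3-dihydro-4H-pyran-4-one (racemic), via silyl enol ether cycloadduct 3 (not isolated)
Conditions: ZnCl2 (cat.), THF, rt; then CF3CO2H (cat.), CH2Cl2, 0 °C
Reagents that add atoms: none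
Why: Lewis-acid-promoted hetero-Diels–Alder reaction of the electron-rich diene with an aryl aldehyde; a catalytic trace of acid then expels methanol and the silyl group from 3 to give the vinylogous ester, mild enough to spare the aryl tert-butyl ether; C2 forms as a racemate.

Step 2
Reactants: 4 2-(4-tert-butoxyphenyl)-2,3-dihydro-4H-pyran-4-one
Product: 5 cis-2-(4-tert-butoxyphenyl)-3,4-dihydro-2H-pyran-4-ol (racemic; 2S*,4S*)
Conditions: NaBH4, CeCl3·7H2O, MeOH, −78 → −20 °C
Reagents that add atoms: none
Why: Luche 1,2-reduction of the enone; hydride adds axially to the half-chair that holds the aryl group equatorial, so the new C4 hydroxyl is pseudo-equatorial and cis to the aryl group, controlled by C2.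

Step 3
Reactants: 5 cis-2-(4-tert-butoxyphenyl)-3,4-dihydro-2H-pyran-4-ol
Product: 6 cis-2-(4-tert-butoxyphenyl)-4-(triisopropylsilyloxy)-3,4-dihydro-2H-pyran (racemic; 2S*,4S*)
Conditions: i-Pr3SiCl, imidazole, DMAP (cat.), DMF, rt
Reagents that add atoms: chlorotriisopropylsilane, CC(C)[Si](Cl)(C(C)C)C(C)C
Why: Standard silylation of a secondary allylic alcohol under basic conditions that do not trigger allylic ionisation; the triisopropylsilyl group has no Si–CH3 to be deprotonated in the next step.

Step 4
Reactants: 6 cis-2-(4-tert-butoxyphenyl)-4-(triisopropylsilyloxy)-3,4-dihydro-2H-pyran; 7 dimethyl squarate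
Product: 10 4-[cis-2-(4-tert-butoxyphenyl)-4-(triisopropylsilyloxy)-3,4-dihydro-2H-pyran-6-yl]-2,3,4-trimethoxycyclobut-2-en-1-one (racemic; both epimers at the cyclobutenone carbon), via vinyllithium 8 (not isolated), via lithium alkoxide 9 (not isolated)
Conditions: t-BuLi, THF, −78 → 0 °C; add to 7, THF, −78 °C; then MeOSO2CF3, −78 → 0 °C
Reagents that add atoms: methyl trifluoromethanesulfonate, COS(=O)(=O)C(F)(F)F
Why: Alpha-lithiation of a cyclic enol ether at the vinylic C–H next to oxygen (as for silyl-protected glycals), 1,2-addition of the vinyllithium to one carbonyl of the squarate ester by inverse addition, and O-methylation of the tertiary lithium alkoxide in the same flask; warming to 0 °C lets THF consume excess base before the squarate is met.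

Step 5
Reactants: 10 4-[cis-2-(4-tert-butoxyphenyl)-4-(triisopropylsilyloxy)-3,4-dihydro-2H-pyran-6-yl]-2,3,4-trimethoxycyclobut-2-en-1-one
Product: 13 cis-2-(4-tert-butoxyphenyl)-6,7,8-trimethoxy-4-(triisopropylsilyloxy)chroman-5-ol (racemic; 2S*,4S*), via dienylketene 11 (not isolated), via cyclohexadienone 12 (not isolated)
Conditions: toluene (degassed, 0.01 M), 110 °C, Ar
Reagents that add atoms: none
Why: Heating opens the cyclobutenone by conrotatory 4π electrocyclic cleavage of the bond between the carbonyl carbon and the sp3 carbon, giving the (Z)-dienylketene 11. The ketene carbon then bonds to C5 of the dihydropyran in a thermal 6π electrocyclisation that forms C4a–C5 and closes six-membered ring A as cyclohexa-2,4-dienone 12, and enolisation of 12 aromatises it to phenol 13. This is the Moore rearrangement of 4-alkenyl-4-alkoxycyclobutenones made from squarate esters, a known route to hydroquinone monoethers that has been applied to adducts of lithiated cyclic enol ethers to give chromanols. Ring A is closed in the disrotatory 6π mode between a nucleophilic enol-ether carbon and an electrophilic ketene carbon, a polarity match. No lasting stereocentre is created: C4a of 12 becomes sp2, both epimers of 10 converge because the cyclobutenone sp3 carbon becomes C8, and C2 and C4 are untouched. The selectivity needed is torquoselectivity in the ring opening, secured by the donor methoxyl on the sp3 carbon, which rotates outward and turns the dihydropyranyl group inward beside the ketene. The substitution pattern needs no control because connectivity fixes it: the ketene oxygen becomes the free 5-hydroxyl, the vinylic methoxyls the 6- and 7-methoxyls, and the carbinol methyl ether the 8-methoxyl.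

Step 6
Reactants: 13 cis-2-(4-tert-butoxyphenyl)-6,7,8-trimethoxy-4-(triisopropylsilyloxy)chroman-5-ol
Product: 14 cis-2-(4-tert-butoxyphenyl)-6,7,8-trimethoxy-5-(methoxymethoxy)-4-(triisopropylsilyloxy)chromane (racemic; 2S*,4S*)
Conditions: MeOCH2Cl, i-Pr2NEt, CH2Cl2, 0 → 40 °C
Reagents that add atoms: chloromethyl methyl ether, COCCl
Why: O-alkylation of a phenol with a small, reactive electrophile under mild base; capping the phenol removes the quinone methide pathway and shields ring A from the oxidant of step 8.

Step 7
Reactants: 14 cis-2-(4-tert-butoxyphenyl)-6,7,8-trimethoxy-5-(methoxymethoxy)-4-(triisopropylsilyloxy)chromane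
Product: 15 cis-2-(4-tert-butoxyphenyl)-6,7,8-trimethoxy-5-(methoxymethoxy)chroman-4-ol (racemic; 2S*,4S*)
Conditions: Bu4NF, THF, 0 °C → rt
Reagents that add atoms: none
Why: Fluoride cleavage of a secondary silyl ether; the non-acidic conditions avoid ionisation of the electron-rich benzylic C4–O bond.

Step 8
Reactants: 15 cis-2-(4-tert-butoxyphenyl)-6,7,8-trimethoxy-5-(methoxymethoxy)chroman-4-ol
Product: 17 2-(4-tert-butoxyphenyl)-6,7,8-trimethoxy-5-(methoxymethoxy)-4H-chromen-4-one, via flavanone 16 (not isolated)
Conditions: 2-iodoxybenzoic acid (excess), DMSO, rt → 80 °C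
Reagents that add atoms: none
Why: 2-Iodoxybenzoic acid oxidises the benzylic alcohol to the chromanone at room temperature and, on warming, dehydrogenates the ketone to the enone (alcohol-to-enone oxidation in one flask, known for flavanones to flavones); both stereocentres are erased here as planned.

Step 9
Reactants: 17 2-(4-tert-butoxyphenyl)-6,7,8-trimethoxy-5-(methoxymethoxy)-4H-chromen-4-one
Product: 19 2-(4-tert-butoxyphenyl)-3-hydroxy-6,7,8-trimethoxy-5-(methoxymethoxy)-4H-chromen-4-one, via flavone epoxide 18 (not isolated)
Conditions: dimethyldioxirane (acetone), CH2Cl2, 0 °C; then TsOH·H2O (cat.), CH2Cl2, rt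
Reagents that add atoms: dimethyldioxirane, CC1(C)OO1
Why: Dimethyldioxirane epoxidises the C2=C3 bond of flavones under neutral conditions, and a trace of acid opens the epoxide at C2 (cation stabilised by O1 and the alkoxyphenyl group) with loss of the C3 proton to give the 3-hydroxyflavone; the method is established for polymethoxyflavones.

Step 10
Reactants: 19 2-(4-tert-butoxyphenyl)-3-hydroxy-6,7,8-trimethoxy-5-(methoxymethoxy)-4H-chromen-4-one
Product: 20 3,5-dihydroxy-2-(4-hydroxyphenyl)-6,7,8-trimethoxy-4H-chromen-4-one (3,5,4'-trihydroxy-6,7,8-trimethoxyflavone)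
Conditions: HCl (4 M in 1,4-dioxane), MeOH, 50 °C
Reagents that add atoms: none
Why: Acid-catalysed acetal exchange removes the methoxymethyl group and SN1 cleavage removes the aryl tert-butyl ether, while aryl methyl ethers and the flavonol core are inert; any material that lost its methoxymethyl group in step 9 converges here.

## Compound list

1 | 4-tert-butoxybenzaldehyde | O=Cc1ccc(OC(C)(C)C)cc1 | starting material
2 | (E)-1-methoxy-3-(trimethylsilyloxy)buta-1,3-diene | CO/C=C/C(=C)O[Si](C)(C)C | starting material
3 | 2-(4-tert-butoxyphenyl)-6-methoxy-4-(trimethylsilyloxy)-3,6-dihydro-2H-pyran (racemic, mixture of C6 epimers) | COC1C=C(O[Si](C)(C)C)CC(c2ccc(OC(C)(C)C)cc2)O1 | intermediate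
4 | 2-(4-tert-butoxyphenyl)-2,3-dihydro-4H-pyran-4-one (racemic) | C1=CC(=O)C[C@@H](c2ccc(OC(C)(C)C)cc2)O1 | intermediate
5 | cis-2-(4-tert-butoxyphenyl)-3,4-dihydro-2H-pyran-4-ol (racemic, 2S*,4S*) | C1=C[C@@H](O)C[C@@H](c2ccc(OC(C)(C)C)cc2)O1 | intermediate
6 | cis-2-(4-tert-butoxyphenyl)-4-(triisopropylsilyloxy)-3,4-dihydro-2H-pyran (racemic, 2S*,4S*) | C1=C[C@@H](O[Si](C(C)C)(C(C)C)C(C)C)C[C@@H](c2ccc(OC(C)(C)C)cc2)O1 | intermediate
7 | dimethyl squarate (3,4-dimethoxycyclobut-3-ene-1,2-dione) | COC1=C(OC)C(=O)C1=O | starting material
8 | [cis-2-(4-tert-butoxyphenyl)-4-(triisopropylsilyloxy)-3,4-dihydro-2H-pyran-6-yl]lithium | [Li]C1=C[C@@H](O[Si](C(C)C)(C(C)C)C(C)C)C[C@@H](c2ccc(OC(C)(C)C)cc2)O1 | intermediate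
9 | lithium 1-[cis-2-(4-tert-butoxyphenyl)-4-(triisopropylsilyloxy)-3,4-dihydro-2H-pyran-6-yl]-2,3-dimethoxy-4-oxocyclobut-2-en-1-olate (both epimers at the carbinol carbon) | [Li]OC1(C(OC)=C(OC)C1=O)C1=C[C@@H](O[Si](C(C)C)(C(C)C)C(C)C)C[C@@H](c2ccc(OC(C)(C)C)cc2)O1 | intermediate
10 | 4-[cis-2-(4-tert-butoxyphenyl)-4-(triisopropylsilyloxy)-3,4-dihydro-2H-pyran-6-yl]-2,3,4-trimethoxycyclobut-2-en-1-one (racemic, both epimers at the cyclobutenone carbon) | COC1(C(OC)=C(OC)C1=O)C1=C[C@@H](O[Si](C(C)C)(C(C)C)C(C)C)C[C@@H](c2ccc(OC(C)(C)C)cc2)O1 | intermediate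
11 | (3Z)-4-[cis-2-(4-tert-butoxyphenyl)-4-(triisopropylsilyloxy)-3,4-dihydro-2H-pyran-6-yl]-2,3,4-trimethoxybuta-1,3-dien-1-one | COC(=C=O)/C(OC)=C(OC)\C1=C[C@@H](O[Si](C(C)C)(C(C)C)C(C)C)C[C@@H](c2ccc(OC(C)(C)C)cc2)O1 | intermediate
12 | cis-2-(4-tert-butoxyphenyl)-6,7,8-trimethoxy-4-(triisopropylsilyloxy)-2,3,4,4a-tetrahydro-5H-chromen-5-one (C4a unassigned) | O=C1C(OC)=C(OC)C(OC)=C2O[C@H](c3ccc(OC(C)(C)C)cc3)C[C@H](O[Si](C(C)C)(C(C)C)C(C)C)C12 | intermediate
13 | cis-2-(4-tert-butoxyphenyl)-6,7,8-trimethoxy-4-(triisopropylsilyloxy)chroman-5-ol (racemic, 2S*,4S*) | COc1c(OC)c(O)c2c(c1OC)O[C@H](c1ccc(OC(C)(C)C)cc1)C[C@@H]2O[Si](C(C)C)(C(C)C)C(C)C | intermediate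
14 | cis-2-(4-tert-butoxyphenyl)-6,7,8-trimethoxy-5-(methoxymethoxy)-4-(triisopropylsilyloxy)chromane (racemic, 2S*,4S*) | COc1c(OC)c(OCOC)c2c(c1OC)O[C@H](c1ccc(OC(C)(C)C)cc1)C[C@@H]2O[Si](C(C)C)(C(C)C)C(C)C | intermediate
15 | cis-2-(4-tert-butoxyphenyl)-6,7,8-trimethoxy-5-(methoxymethoxy)chroman-4-ol (racemic, 2S*,4S*) | COc1c(OC)c(OCOC)c2c(c1OC)O[C@H](c1ccc(OC(C)(C)C)cc1)C[C@@H]2O | intermediate
16 | 2-(4-tert-butoxyphenyl)-6,7,8-trimethoxy-5-(methoxymethoxy)chroman-4-one (racemic) | COc1c(OC)c(OCOC)c2c(c1OC)O[C@H](c1ccc(OC(C)(C)C)cc1)CC2=O | intermediate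
17 | 2-(4-tert-butoxyphenyl)-6,7,8-trimethoxy-5-(methoxymethoxy)-4H-chromen-4-one | COc1c(OC)c(OCOC)c2c(=O)cc(-c3ccc(OC(C)(C)C)cc3)oc2c1OC | intermediate
18 | 2-(4-tert-butoxyphenyl)-2,3-epoxy-6,7,8-trimethoxy-5-(methoxymethoxy)chroman-4-one (racemic, cis-fused) | COc1c(OC)c(OCOC)c2c(c1OC)O[C@@]1(c3ccc(OC(C)(C)C)cc3)O[C@H]1C2=O | intermediate
19 | 2-(4-tert-butoxyphenyl)-3-hydroxy-6,7,8-trimethoxy-5-(methoxymethoxy)-4H-chromen-4-one | COc1c(OC)c(OCOC)c2c(=O)c(O)c(-c3ccc(OC(C)(C)C)cc3)oc2c1OC | intermediate
20 | 3,5-dihydroxy-2-(4-hydroxyphenyl)-6,7,8-trimethoxy-4H-chromen-4-one | COc1c(OC)c(O)c2c(=O)c(O)c(-c3ccc(O)cc3)oc2c1OC | target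

## Step count and risks

Total steps: 10. Longest linear sequence: 10 steps (1 to 20); 2 and 7 enter as purchased reagents.

**Step 5 (key step).** The cascade itself is expected to be reliable. The likely failure is loss of silanol from the new ortho-hydroxybenzylic silyl ether at 110 °C through an ortho-quinone methide. A second risk is slowing of the 6π closure by the bulky silyloxy group next to the bond-forming carbon, which gives the ketene time to decompose.
Fallback: the oxidation level of the pyran is changed before the ring expansion, keeping the same bond formation and ring closure. Setting out from 10, the silyl group is removed (Bu4NF, AcOH, THF, 0 °C) to give 4-[cis-2-(4-tert-butoxyphenyl)-4-hydroxy-3,4-dihydro-2H-pyran-6-yl]-2,3,4-trimethoxycyclobut-2-en-1-one F1. The allylic alcohol is oxidised with MnO2 in CH2Cl2 to 2-(4-tert-butoxyphenyl)-6-(1,2,3-trimethoxy-4-oxocyclobut-2-en-1-yl)-2,3-dihydro-4H-pyran-4-one F2. Thermolysis of F2 in toluene should then give 2-(4-tert-butoxyphenyl)-5-hydroxy-6,7,8-trimethoxychroman-4-one F3, a hydrogen-bonded 5-hydroxyflavanone with no benzylic leaving group and a far less oxidisable phenol. Methoxymethylation of F3 (MeOCH2Cl, i-Pr2NEt) comes back to the route at 16, which is dehydrogenated as in step 8.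

**Step 4.** The likely failure is competing deprotonation at the benzylic C2–H, which is also alpha to the ring oxygen, so that C6 metalation is incomplete and the material fragments.
Fallback: the vinyllithium is made by tin–lithium exchange instead of deprotonation, as is done for glycals with base-sensitive groups. Setting out from 6, thiophenol is added across the enol ether (PhSH, PPh3·HBr cat., CH2Cl2) to give cis-2-(4-tert-butoxyphenyl)-6-(phenylthio)-4-(triisopropylsilyloxy)tetrahydro-2H-pyran F4. Oxidation with mCPBA gives the sulfone cis-2-(4-tert-butoxyphenyl)-6-(phenylsulfonyl)-4-(triisopropylsilyloxy)tetrahydro-2H-pyran F5. Deprotonation alpha to sulfur (LiN(i-Pr)2, THF, −78 °C) and quenching with Bu3SnCl gives the alpha-stannyl sulfone cis-2-(4-tert-butoxyphenyl)-6-(phenylsulfonyl)-6-(tributylstannyl)-4-(triisopropylsilyloxy)tetrahydro-2H-pyran F6. With i-Pr2NEt, F6 loses benzenesulfinic acid to give cis-2-(4-tert-butoxyphenyl)-6-(tributylstannyl)-4-(triisopropylsilyloxy)-3,4-dihydro-2H-pyran F7. Treatment of F7 with n-BuLi at −78 °C comes back to the route at 8.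

**Step 8.** The likely failure is that the dehydrogenation half stalls at the flavanone or is accompanied by oxidative damage to the electron-rich rings at 80 °C.
Fallback: the two oxidations are separated and the second is run through a silyl enol ether. Setting out from 15, Dess–Martin periodinane (NaHCO3, CH2Cl2) gives 16, now isolated. Enolate trapping (LiN(SiMe3)2, Me3SiCl, THF, −78 °C) gives 2-(4-tert-butoxyphenyl)-6,7,8-trimethoxy-5-(methoxymethoxy)-4-(trimethylsilyloxy)-2H-chromene F8. Saegusa–Ito oxidation of F8 with Pd(OAc)2 (divalent palladium) in MeCN comes back to the route at 17.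

**Step 9.** The likely failure is slow epoxidation of the electron-poor C2=C3 bond, which lets the oxidant attack the pentaoxygenated ring A instead.
Fallback: the oxygen is introduced by a carbanion route. Setting out from 17, C3 is lithiated (LiN(i-Pr)2, THF, −78 °C) and trapped with B(OMe)3 to give dimethyl [2-(4-tert-butoxyphenyl)-6,7,8-trimethoxy-5-(methoxymethoxy)-4-oxo-4H-chromen-3-yl]boronate F9. Oxidation of F9 with H2O2/AcOH comes back to the route at 19.

## Further compounds

F1 | step 5 | 4-[cis-2-(4-tert-butoxyphenyl)-4-hydroxy-3,4-dihydro-2H-pyran-6-yl]-2,3,4-trimethoxycyclobut-2-en-1-one | COC1(C(OC)=C(OC)C1=O)C1=C[C@@H](O)C[C@@H](c2ccc(OC(C)(C)C)cc2)O1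
F2 | step 5 | 2-(4-tert-butoxyphenyl)-6-(1,2,3-trimethoxy-4-oxocyclobut-2-en-1-yl)-2,3-dihydro-4H-pyran-4-one | COC1(C(OC)=C(OC)C1=O)C1=CC(=O)C[C@@H](c2ccc(OC(C)(C)C)cc2)O1
F3 | step 5 | 2-(4-tert-butoxyphenyl)-5-hydroxy-6,7,8-trimethoxychroman-4-one | COc1c(OC)c(O)c2c(c1OC)O[C@H](c1ccc(OC(C)(C)C)cc1)CC2=O
F4 | step 4 | cis-2-(4-tert-butoxyphenyl)-6-(phenylthio)-4-(triisopropylsilyloxy)tetrahydro-2H-pyran (mixture of C6 epimers) | c1ccccc1SC1C[C@@H](O[Si](C(C)C)(C(C)C)C(C)C)C[C@@H](c2ccc(OC(C)(C)C)cc2)O1
F5 | step 4 | cis-2-(4-tert-butoxyphenyl)-6-(phenylsulfonyl)-4-(triisopropylsilyloxy)tetrahydro-2H-pyran (mixture of C6 epimers) | O=S(=O)(c1ccccc1)C1C[C@@H](O[Si](C(C)C)(C(C)C)C(C)C)C[C@@H](c2ccc(OC(C)(C)C)cc2)O1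
F6 | step 4 | cis-2-(4-tert-butoxyphenyl)-6-(phenylsulfonyl)-6-(tributylstannyl)-4-(triisopropylsilyloxy)tetrahydro-2H-pyran | CCCC[Sn](CCCC)(CCCC)C1(S(=O)(=O)c2ccccc2)C[C@@H](O[Si](C(C)C)(C(C)C)C(C)C)C[C@@H](c2ccc(OC(C)(C)C)cc2)O1
F7 | step 4 | cis-2-(4-tert-butoxyphenyl)-6-(tributylstannyl)-4-(triisopropylsilyloxy)-3,4-dihydro-2H-pyran | CCCC[Sn](CCCC)(CCCC)C1=C[C@@H](O[Si](C(C)C)(C(C)C)C(C)C)C[C@@H](c2ccc(OC(C)(C)C)cc2)O1
F8 | step 8 | 2-(4-tert-butoxyphenyl)-6,7,8-trimethoxy-5-(methoxymethoxy)-4-(trimethylsilyloxy)-2H-chromene | COc1c(OC)c(OCOC)c2c(c1OC)O[C@H](c1ccc(OC(C)(C)C)cc1)C=C2O[Si](C)(C)C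
F9 | step 9 | dimethyl [2-(4-tert-butoxyphenyl)-6,7,8-trimethoxy-5-(methoxymethoxy)-4-oxo-4H-chromen-3-yl]boronate | COc1c(OC)c(OCOC)c2c(=O)c(B(OC)OC)c(-c3ccc(OC(C)(C)C)cc3)oc2c1OC
A1 | alternative 1 | 3,4,5,6-tetramethoxy-2-(trimethylsilyl)phenyl trifluoromethanesulfonate | COc1c(OC)c(OC)c(OC)c(OS(=O)(=O)C(F)(F)F)c1[Si](C)(C)C
A2 | alternative 1 | 3,4,5,6-tetramethoxybenzyne (1,2-didehydro-3,4,5,6-tetramethoxybenzene) | COC1=C(OC)C(OC)=C(OC)C#C1
A3 | alternative 1 | 3-(4-benzyloxyphenyl)propiolic acid | O=C(O)C#Cc1ccc(OCc2ccccc2)cc1
A4 | alternative 1 | 2-(4-benzyloxyphenyl)-5,6,7,8-tetramethoxychromen-4-one | COc1c(OC)c(OC)c2c(=O)cc(-c3ccc(OCc4ccccc4)cc3)oc2c1OC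
A5 | alternative 2 | 2-(benzyloxy)-1-(4-benzyloxyphenyl)-3-(2,3,4,5-tetramethoxyphenyl)propane-1,3-dione | COc1cc(C(=O)C(OCc2ccccc2)C(=O)c2ccc(OCc3ccccc3)cc2)c(OC)c(OC)c1OC
A6 | alternative 2 | 2-(benzyloxy)-1-(4-benzyloxyphenyl)-3-(4,5-dimethoxy-3,6-dioxocyclohexa-1,4-dien-1-yl)propane-1,3-dione | COC1=C(OC)C(=O)C(C(=O)C(OCc2ccccc2)C(=O)c2ccc(OCc3ccccc3)cc2)=CC1=O
A7 | alternative 2 | 3-(benzyloxy)-2-(4-benzyloxyphenyl)-5,8-dihydroxy-6,7-dimethoxychromen-4-one | COc1c(OC)c(O)c2c(=O)c(OCc3ccccc3)c(-c3ccc(OCc4ccccc4)cc3)oc2c1O
A8 | alternative 3 | 2,3,4,5-tetramethoxyphenol | COc1cc(O)c(OC)c(OC)c1OC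
A9 | alternative 3 | ethyl 2-(benzyloxy)-3-(4-benzyloxyphenyl)-3-oxopropanoate | CCOC(=O)C(OCc1ccccc1)C(=O)c1ccc(OCc2ccccc2)cc1
A10 | alternative 3 | 3-(benzyloxy)-2-(4-benzyloxyphenyl)-5,6,7,8-tetramethoxychromen-4-one | COc1c(OC)c(OC)c2c(=O)c(OCc3ccccc3)c(-c3ccc(OCc4ccccc4)cc3)oc2c1OC
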